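## Retrosynthetic overview

1. Last step: one BCl3 operation frees the three benzyl-protected phenols and the carbonyl-chelated ortho-methoxy group of the fully assembled precursor.
2. Key disconnection: Cα(aryl ketone)–C3(chromone), two carbons that are both normally nucleophilic α-carbons. Cα is made electrophilic as a chiral dirhodium carbene (enolonium equivalent) from an α-diazoketone and is attacked by the α-carbon of an o-hydroxyaryl enaminone; this sets the only stereocentre.
3. Ring order: all benzene rings are bought. The only ring made is the pyran-4-one ring of the chromone, closed in the same flask right after the key C–C bond (phenol addition, loss of Me2NH).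
4. Diazoketone ⇐ diazo transfer ⇐ 3,3-diarylpropiophenone ⇐ rhodium-catalysed aryl 1,4-addition ⇐ chalcone ⇐ Claisen–Schmidt condensation.
5. Enaminone ⇐ 4'-benzyloxy-2'-hydroxyacetophenone + DMF dimethyl acetal.

Assumption: the target stereocentre is (R) by CIP analysis of the given SMILES; the sense of induction in step 5 cannot be predicted with certainty, so the route is written with Rh2(S-NTTL)4 (dirhodium tetrakis[N-(1,8-naphthaloyl)-(S)-tert-leucinate]) and the mirror-image catalyst Rh2(R-NTTL)4 is used instead if the first run gives the (S)-product.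

## Route

Step 1
Reactants: 1 1-(2,4-dimethoxyphenyl)ethan-1-one; 2 4-(benzyloxy)benzaldehyde
Product: 3 (E)-3-[4-(benzyloxy)phenyl]-1-(2,4-dimethoxyphenyl)prop-2-en-1-one
Conditions: NaOH (40% aq.), EtOH, rt, 16 h
Reagents that add atoms: none
Why: Claisen–Schmidt aldol condensation of a methyl aryl ketone with a non-enolisable aldehyde gives the conjugated (E)-chalcone, which crystallises from the medium; no stereocentre is formed.

Step 2
Reactants: 3 (E)-3-[4-(benzyloxy)phenyl]-1-(2,4-dimethoxyphenyl)prop-2-en-1-one; 4 [4-(benzyloxy)phenyl]boronic acid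
Product: 5 3,3-bis[4-(benzyloxy)phenyl]-1-(2,4-dimethoxyphenyl)propan-1-one
Conditions: [Rh(cod)OH]2 (2 mol%), 4 (1.5 equiv), dioxane/H2O 10:1, 80 °C
Reagents that add atoms: none
Why: Hayashi–Miyaura rhodium-catalysed 1,4-addition of an arylboronic acid to an enone (aryl-rhodium insertion, then protonolysis by water); the two β-aryl groups are identical, so no stereocentre arises and an achiral diene ligand suffices.

Step 3
Reactants: 5 3,3-bis[4-(benzyloxy)phenyl]-1-(2,4-dimethoxyphenyl)propan-1-one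
Product: 7 3,3-bis[4-(benzyloxy)phenyl]-2-diazo-1-(2,4-dimethoxyphenyl)propan-1-one, via alpha-trifluoroacetyl ketone 6 (not isolated)
Conditions: LiN(SiMe3)2 (1.1 equiv), THF, −78 °C; CF3CO2CH2CF3 (1.2 equiv), −78 °C; 1 M HCl quench, crude 6 used at once without purification; 4-AcNHC6H4SO2N3 (1.5 equiv), Et3N (1.5 equiv), H2O (1 equiv), MeCN, rt
Reagents that add atoms: 4-acetamidobenzenesulfonyl azide (p-ABSA), CC(=O)Nc1ccc(cc1)S(=O)(=O)N=[N+]=[N-] (gives the two diazo nitrogens); 2,2,2-trifluoroethyl trifluoroacetate, O=C(OCC(F)(F)F)C(F)(F)F (gives the CF3CO group of 6 only, lost again in the transfer)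
Why: Regitz-type detrifluoroacetylative diazo transfer (Danheiser protocol): Claisen trifluoroacetylation activates the only enolisable position, and the 1,3-diketone enolate then adds to the sulfonyl azide and fragments with loss of the N-trifluoroacetyl sulfonamide; no stereocentre.

Step 4
Reactants: 8 1-[4-(benzyloxy)-2-hydroxyphenyl]ethan-1-one
Product: 9 (E)-1-[4-(benzyloxy)-2-hydroxyphenyl]-3-(dimethylamino)prop-2-en-1-one
Conditions: Me2NCH(OMe)2 (2 equiv), PhMe, 90 °C, 3 h
Reagents that add atoms: N,N-dimethylformamide dimethyl acetal, COC(OC)N(C)C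
Why: Aminomethylenation of the methyl ketone by an amide acetal gives the vinylogous amide as its thermodynamic (E)-isomer, leaving the hydrogen-bonded ortho phenol free for the later ring closure.

Step 5
Reactants: 7 3,3-bis[4-(benzyloxy)phenyl]-2-diazo-1-(2,4-dimethoxyphenyl)propan-1-one; 9 (E)-1-[4-(benzyloxy)-2-hydroxyphenyl]-3-(dimethylamino)prop-2-en-1-one
Product: 11 7-(benzyloxy)-3-[(2R)-3,3-bis[4-(benzyloxy)phenyl]-1-(2,4-dimethoxyphenyl)-1-oxopropan-2-yl]-4H-chromen-4-one, via C-alkylated enaminone 10 (not isolated)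
Conditions: Rh2(S-NTTL)4 (2 mol%), 9 (2 equiv), CH2Cl2/PhMe 1:1, −78 °C, 7 added over 2 h; then AcOH (5 equiv), −78 °C → rt
Reagents that add atoms: none
Why: Proposed new method: the divalent-rhodium carbene formed from 7 is an α-electrophilic ketone (enolonium equivalent) that is attacked by the nucleophilic α-carbon of vinylogous amide 9 to give an iminium/rhodium-enolate zwitterion, whose proton transfer on the metal (before a free enol is released) gives 10 with the (R)-centre fixed by the chiral crown of tert-leucinate ligands, after which the phenol adds to the β-aminoenone and Me2NH is lost under acid to close the pyranone ring; the bulky carboxylates and −78 °C are chosen to slow the competing 1,2-hydride shift of the benzhydrylic β-hydrogen, and the closest known reaction types are the enantioselective dirhodium-catalysed C–H functionalisation of indoles by α-alkyl-α-diazoesters at −78 °C and the achiral carbene or electrophile coupling/cyclisation of o-hydroxyaryl enaminones to 3-substituted chromones.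

Step 6
Reactants: 11 7-(benzyloxy)-3-[(2R)-3,3-bis[4-(benzyloxy)phenyl]-1-(2,4-dimethoxyphenyl)-1-oxopropan-2-yl]-4H-chromen-4-one
Product: 12 (2R)-1-(2-hydroxy-4-methoxyphenyl)-2-(7-hydroxy-4-oxo-4H-chromen-3-yl)-3,3-bis(4-hydroxyphenyl)propan-1-one
Conditions: BCl3 (1 M in CH2Cl2, 10 equiv), C6HMe5 (9 equiv), CH2Cl2, −78 °C → 0 °C; H2O quench
Reagents that add atoms: none
Why: Lewis-acid ether cleavage: BCl3 with pentamethylbenzene as a non-basic benzyl-cation scavenger removes the three aryl benzyl ethers at −78 °C, and on warming the boron chelate of the aryl ketone cleaves only the ortho methyl ether (chelation-directed demethylation) while the para methyl ether survives; the medium is never basic, so the α-stereocentre is not epimerised.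

## Compound list

1 | 1-(2,4-dimethoxyphenyl)ethan-1-one (2',4'-dimethoxyacetophenone) | COc1ccc(C(C)=O)c(OC)c1 | starting material
2 | 4-(benzyloxy)benzaldehyde | O=Cc1ccc(OCc2ccccc2)cc1 | starting material
3 | (E)-3-[4-(benzyloxy)phenyl]-1-(2,4-dimethoxyphenyl)prop-2-en-1-one | COc1ccc(C(=O)/C=C/c2ccc(OCc3ccccc3)cc2)c(OC)c1 | intermediate
4 | [4-(benzyloxy)phenyl]boronic acid | OB(O)c1ccc(OCc2ccccc2)cc1 | starting material
5 | 3,3-bis[4-(benzyloxy)phenyl]-1-(2,4-dimethoxyphenyl)propan-1-one | COc1ccc(C(=O)CC(c2ccc(OCc3ccccc3)cc2)c2ccc(OCc3ccccc3)cc2)c(OC)c1 | intermediate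
6 | 2-{bis[4-(benzyloxy)phenyl]methyl}-1-(2,4-dimethoxyphenyl)-4,4,4-trifluorobutane-1,3-dione (racemic, largely enolised; not isolated) | COc1ccc(C(=O)C(C(=O)C(F)(F)F)C(c2ccc(OCc3ccccc3)cc2)c2ccc(OCc3ccccc3)cc2)c(OC)c1 | intermediate
7 | 3,3-bis[4-(benzyloxy)phenyl]-2-diazo-1-(2,4-dimethoxyphenyl)propan-1-one | COc1ccc(C(=O)C(=[N+]=[N-])C(c2ccc(OCc3ccccc3)cc2)c2ccc(OCc3ccccc3)cc2)c(OC)c1 | intermediate
8 | 1-[4-(benzyloxy)-2-hydroxyphenyl]ethan-1-one | CC(=O)c1ccc(OCc2ccccc2)cc1O | starting material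
9 | (E)-1-[4-(benzyloxy)-2-hydroxyphenyl]-3-(dimethylamino)prop-2-en-1-one | CN(C)/C=C/C(=O)c1ccc(OCc2ccccc2)cc1O | intermediate
10 | (3R)-1-[4-(benzyloxy)-2-hydroxyphenyl]-3-{bis[4-(benzyloxy)phenyl]methyl}-4-(2,4-dimethoxyphenyl)-2-[(dimethylamino)methylidene]butane-1,4-dione (C-alkylated enaminone; C=C geometry not defined, both isomers cyclise; not isolated) | COc1ccc(C(=O)[C@@H](C(=CN(C)C)C(=O)c2ccc(OCc3ccccc3)cc2O)C(c2ccc(OCc3ccccc3)cc2)c2ccc(OCc3ccccc3)cc2)c(OC)c1 | intermediate
11 | 7-(benzyloxy)-3-[(2R)-3,3-bis[4-(benzyloxy)phenyl]-1-(2,4-dimethoxyphenyl)-1-oxopropan-2-yl]-4H-chromen-4-one | COc1ccc(C(=O)[C@@H](c2coc3cc(OCc4ccccc4)ccc3c2=O)C(c2ccc(OCc3ccccc3)cc2)c2ccc(OCc3ccccc3)cc2)c(OC)c1 | intermediate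
12 | (2R)-1-(2-hydroxy-4-methoxyphenyl)-2-(7-hydroxy-4-oxo-4H-chromen-3-yl)-3,3-bis(4-hydroxyphenyl)propan-1-one (CNP0178475.1) | COc1ccc(C(=O)[C@@H](c2coc3cc(O)ccc3c2=O)C(c2ccc(O)cc2)c2ccc(O)cc2)c(O)c1 | target

## Step count and risks

Total steps: 6 (steps 1–3 build the diazoketone, step 4 the enaminone, steps 5–6 join and unmask).
Longest linear sequence: 5 steps (1, 2, 3, 5, 6).
Compound 11 is recrystallised (or passed over a chiral stationary phase) to >99% ee before step 6 if step 5 falls short.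

Three steps most likely to fail:

**Step 5 (key step).** The carbene may undergo 1,2-hydride shift to the enone ArCOCH=CAr2, the zwitterion may close through the enolate oxygen to a furan, or ee may be lost if a free enol is released. The fallback sets out from 1 and 9 and comes back to the route at 12. Ketone 1 is taken, by the same trifluoroacetylation/diazo transfer as in step 3, through 1-(2,4-dimethoxyphenyl)-4,4,4-trifluorobutane-1,3-dione F1 to the terminal diazoketone 2-diazo-1-(2,4-dimethoxyphenyl)ethan-1-one F2, which has no β-hydrogen. With Rh2(OAc)4 in CH2Cl2 its carbene is trapped by 9 to give 1-[4-(benzyloxy)-2-hydroxyphenyl]-4-(2,4-dimethoxyphenyl)-2-[(dimethylamino)methylidene]butane-1,4-dione F3, which cyclises with AcOH to 7-(benzyloxy)-3-[2-(2,4-dimethoxyphenyl)-2-oxoethyl]-4H-chromen-4-one F4. The stereocentre is then set in a separate step. Bis(4-hydroxyphenyl)methanol F5 (NaBH4 reduction of commercial 4,4'-dihydroxybenzophenone) is dehydrated by a chiral BINOL-derived phosphoric acid such as TRIP (enantiomer chosen to give R) to 4-[(4-hydroxyphenyl)methylidene]cyclohexa-2,5-dien-1-one F6. The phosphate-bound enol of F4 adds to it in a 1,6-fashion to give 7-(benzyloxy)-3-[(2R)-1-(2,4-dimethoxyphenyl)-3,3-bis(4-hydroxyphenyl)-1-oxopropan-2-yl]-4H-chromen-4-one F7. The conditions of step 6 (BCl3, C6HMe5) then convert F7 into 12.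

**Step 3 (diazo transfer).** The hindered, α-branched diketone enolate may react slowly with the sulfonyl azide, or 6 may revert to 5. The fallback sets out from 5 and comes back to the route at 7. Nitrosation of the methylene of 5 (tBuONO, KOtBu, THF, 0 °C) gives 3,3-bis[4-(benzyloxy)phenyl]-1-(2,4-dimethoxyphenyl)-2-(hydroxyimino)propan-1-one F8. A Forster reaction (NH2Cl made from NaOCl and aqueous NH3, 0 °C) then converts the oxime into diazoketone 7.

**Step 6 (global unmasking).** The para methyl ether may also be cleaved, or Lewis-acid-promoted enolisation may erode ee during the warmer demethylation phase. The fallback sets out from 11 and comes back to the route at 12. Neutral hydrogenolysis (H2, Pd(OH)2/C, EtOAc/THF, rt) first removes the benzyl groups to give 3-[(2R)-1-(2,4-dimethoxyphenyl)-3,3-bis(4-hydroxyphenyl)-1-oxopropan-2-yl]-7-hydroxy-4H-chromen-4-one F9. MgI2·OEt2 (PhMe/Et2O, 50 °C) then cleaves only the carbonyl-chelated ortho methyl ether to give 12.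

## Further compounds

F1 | step 5 | 1-(2,4-dimethoxyphenyl)-4,4,4-trifluorobutane-1,3-dione | COc1ccc(C(=O)CC(=O)C(F)(F)F)c(OC)c1
F2 | step 5 | 2-diazo-1-(2,4-dimethoxyphenyl)ethan-1-one | COc1ccc(C(=O)C=[N+]=[N-])c(OC)c1
F3 | step 5 | 1-[4-(benzyloxy)-2-hydroxyphenyl]-4-(2,4-dimethoxyphenyl)-2-[(dimethylamino)methylidene]butane-1,4-dione | COc1ccc(C(=O)CC(=CN(C)C)C(=O)c2ccc(OCc3ccccc3)cc2O)c(OC)c1
F4 | step 5 | 7-(benzyloxy)-3-[2-(2,4-dimethoxyphenyl)-2-oxoethyl]-4H-chromen-4-one | COc1ccc(C(=O)Cc2coc3cc(OCc4ccccc4)ccc3c2=O)c(OC)c1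
F5 | step 5 | bis(4-hydroxyphenyl)methanol | OC(c1ccc(O)cc1)c1ccc(O)cc1
F6 | step 5 | 4-[(4-hydroxyphenyl)methylidene]cyclohexa-2,5-dien-1-one | O=C1C=CC(=Cc2ccc(O)cc2)C=C1
F7 | step 5 | 7-(benzyloxy)-3-[(2R)-1-(2,4-dimethoxyphenyl)-3,3-bis(4-hydroxyphenyl)-1-oxopropan-2-yl]-4H-chromen-4-one | COc1ccc(C(=O)[C@@H](c2coc3cc(OCc4ccccc4)ccc3c2=O)C(c2ccc(O)cc2)c2ccc(O)cc2)c(OC)c1
F8 | step 3 | 3,3-bis[4-(benzyloxy)phenyl]-1-(2,4-dimethoxyphenyl)-2-(hydroxyimino)propan-1-one | COc1ccc(C(=O)C(=NO)C(c2ccc(OCc3ccccc3)cc2)c2ccc(OCc3ccccc3)cc2)c(OC)c1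
F9 | step 6 | 3-[(2R)-1-(2,4-dimethoxyphenyl)-3,3-bis(4-hydroxyphenyl)-1-oxopropan-2-yl]-7-hydroxy-4H-chromen-4-one | COc1ccc(C(=O)[C@@H](c2coc3cc(O)ccc3c2=O)C(c2ccc(O)cc2)c2ccc(O)cc2)c(OC)c1
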